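**Remark on the chemistry.** The target is taken with Z geometry at C2=C3, C4=C5 and C8=C9 and with the configuration 6S,7S,10S,11R,12S,14S,15R, as its SMILES specifies. Ansamycin numbering is used throughout: C1 is the amide carbonyl, C15 the benzylic carbon, C16–C21 the arene, and nitrogen sits on C20. C7 is carried as a TBS ether through the ring closure and the methylation, and the carbamate is put on afterwards.

## Analysis of the target

The target is a 19-membered ansa lactam in which the C1–C15 chain spans the meta positions C16 and C20 of a hydroquinone ring (C16–C21, hydroxyls at C18 and C21). The chain carries a (2Z,4Z)-2-methyldienamide, a Z trisubstituted C8=C9 alkene, methyl ethers at C6, C11, C12 and C15, a primary carbamate at C7 and C-methyl groups at C2, C8, C10 and C14. The seven stereocentres form three groups that cannot control one another: the syn C6/C7 pair, the C10–C11–C12 triad (10,11-syn, 11,12-anti) and the syn C14/C15 pair. C8=C9 separates the first two groups and the C13 methylene the last two. The hydroquinone oxidises in air, the carbamate is allylic, and the three Z alkenes are the less stable geometries, so they must be made under kinetic control and kept from acid, strong base and heat. The difficulties are the closure of a large ring, the remote stereochemical groups and the acylation of an aniline flanked by a methoxy group. The strategy rests on C11 and C12: they are the only neighbouring ring carbons that carry the same oxygen substituent, and each is bonded to only one other carbon (C10 and C13). Both can therefore come from aldehyde carbons, and the two hydroxyls that result are methylated together without being told apart.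

## Retrosynthetic reasoning

**43 ⇒ 42 ⇒ 41 (oxidation state of the arene).** The air-sensitive hydroquinone is revealed last. Backwards, the two phenolic O–H bonds become the aryl methyl ethers of 41 by way of quinone 42. The methyl ethers come with starting material 1 and survive base, hydride, electron-transfer reduction and alkylating agents. The forward oxidation can only give the para-quinone, because C18 and C21 are the only para-disposed oxygens.

**41 ⇒ 39 ⇒ 38 ⇒ 37 (C7 O–carbamoyl bond, then both O–CH3 bonds at C11 and C12).** The carbamate is cut first because a primary carbamate would compete for the alkylating agent in the methylation and would need a C7 protecting group orthogonal to those on C11 and C12. As a silyl ether, C7 needs no extra handling. The two methyl groups are cut together to diol 37, so neither oxygen has to be distinguished.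

**37 ⇒ 35 (C11–C12 bond, ring closure).** This bond is chosen because both carbons end up as identical carbinol carbons, so two aldehydes of the same polarity can be joined reductively. One step gives the ring, one skeletal bond and two stereocentres, and neither half needs a separate asymmetric construction of the C11/C12 pair. The forward reaction must close a 19-membered ring at high dilution, obey the C10 centre at C11, deliver the anti relationship at C12 and leave the dienamide alone.

**35 ⇒ 34 ⇒ 33 (oxidation level at C11 and C12).** The dialdehyde 35 cannot be stored, because C10 is α to an aldehyde and allylic. It is traced to the bis-primary silyl ether 33, whose two primary silyl groups can be removed in the presence of the hindered secondary one at C7.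

**33 ⇒ 32 + 11 (N–C1 amide bond).** This cut divides the molecule into two halves of similar size, each ending in a protected primary alcohol. The amide is made between two open-chain partners, where a forcing coupling is tolerable. The forward step must acylate a hindered aniline without isomerising C2=C3.

**32 ⇒ 31 ⇒ 30 + 15 (C2=C3), and 30 ⇒ 29 ⇒ 28 ⇒ 26 + 27 (C4=C5).** The diene is grown outwards from C5 by two kinetically Z-selective phosphonate olefinations, each on an aldehyde made just before use. Each geometry is fixed, and can be purified, at the step that creates it.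

**26 ⇒ 25 ⇒ 24 ⇒ 23 ⇒ 21 + 18 (C6–C7 aldol bond).** An auxiliary-controlled aldol between the methoxyacetyl imide 21 and enal 18 sets the syn C6/C7 pair independently of the remote C10 centre. It delivers C5 at the carboxyl level for the olefinations. Imide 21 comes from 19 and 20.

**18 ⇒ 17 ⇒ 16 ⇒ 14 + 15 (C8=C9), and 14 ⇒ 13 ⇒ 12.** The Z trisubstituted alkene comes from the same phosphonate 15. C10 is taken from the chiral pool: in 12 the hydroxymethyl carbon becomes C11 and the ester carbon becomes C9, which turns the R descriptor of 12 into 10S.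

**11 ⇒ 10 ⇒ 9 ⇒ 7 ⇒ 6 ⇒ 3 + 4 (C14–C15 bond), and 3 ⇒ 2 ⇒ 1.** The aniline comes from the nitro group and the C12 hydroxyl from hydroboration of a vinyl group. The vinyl carbinol comes from a Z-crotyl addition to aldehyde 3. This brings C12, C13, C14 and the methyl group from 4 in one step and sets C14/C15 syn. A propionate aldol would deliver only C13–C15 and would need a one-carbon homologation. Aldehyde 3 comes from 1 by nitration ortho to the phenol and O-methylation.

## Alternatives that were turned down

**Alternative 1:** The benzene ring is disconnected at C18–C19, C20–C21 and C16–C21, so that arene and macrocycle form together. The substrate is the open-chain pentacarbonyl[alkenyl(methoxy)carbene]chromium A2, which ends in a terminal N-(4-methoxybenzyl) ynamide. In the forward key step the ynamide inserts into the chromium–carbene bond on warming, one carbonyl ligand inserts, and the dienylketene electrocyclises. Air decomplexation then gives the ansa 4-methoxyphenol A1.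
- For: three C–C bonds, the arene and the 19-membered ring arise in one step. C21–OH and C18–OMe arrive differentiated, and no nitration or hindered aniline acylation is needed. No stereocentre is created in the ring closure, and on that point it is stronger than the pinacol closure.
- Against: nitrogen-substituted alkynes tend to stop after insertion as amino-stabilised carbene complexes instead of taking up the carbonyl ligand. Benzannulation of an ynamide across a ring of this size has no close precedent. A2 would carry a metal carbene beside three further alkenes that can be cyclopropanated or isomerised at the temperature needed. The benzylic N-substituent must later be removed from an anilide. All seven stereocentres, including C11 and C12, must be built into one long chain first.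
- Comparison: the chosen route gives up the stereochemical safety of the ring closure. In return it uses only established reaction types, and its two short fragments need no separate chemistry for C11 and C12.

**Alternative 2:** The aryl–nitrogen bond N–C20 is disconnected, and nitrogen is inserted between C1 and C20 of an 18-membered aryl ketone. In the forward key step the ketoxime A4, with its hydroxyl anti to the arene, is O-sulfonylated. The aryl carbon C20 then migrates from C1 to nitrogen and the ring expands to the 19-membered en-yne lactam A3.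
- For: the hindered aniline never has to be acylated, and an electron-rich aryl group migrates readily and stereospecifically. No stereocentre is formed in the key step, so it is as safe as alternative 3 on configuration and safer than the pinacol closure.
- Against: the oxime geometry decides which group migrates. The ketone is flanked by a doubly ortho-substituted arene and an α-branched alkene, so neither geometry is clearly preferred, and the two interconvert under the acid that the step releases. Alkenyl migration would give the reversed amide. A conjugated en-yne oxime can also cyclise through oxygen or fragment. The 18-membered carbocycle needs its own macrocyclisation, and the alkyne must still be semi-reduced afterwards.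
- Comparison: it needs two ring-forming operations and a late reduction where the chosen route needs one closure. The chosen route makes the amide between open-chain partners and forms the Z,Z-diene before the ring exists.

**Alternative 3:** The C4–C5 bond is disconnected as an alkyne. In the forward key step, ring-closing alkyne metathesis of the seco diyne A6, which has two methyl-capped alkynes, gives the 19-membered en-yne lactam A5. A Z-selective semi-reduction then gives the 4Z alkene.
- For: this reaction type has a strong record for large rings and tolerates ethers and silyl ethers. It forms no stereocentre, and the 4Z geometry from a semi-reduction is secure. On reliability of ring closure and on stereochemical safety it is stronger than the chosen route.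
- Against: one reacting alkyne is conjugated to the 2Z-enamide and the other is propargylic to the C6 ether, and a free anilide N–H is present. The semi-reduction must spare a Z-enamide and a trisubstituted alkene in the ring. The C11/C12 bis-methoxy pair must be made by its own asymmetric steps in the chain, which lengthens the linear sequence.
- Comparison: the chosen route offers step economy at C11 and C12. Bond, ring and both carbinol centres come from two primary alcohols in one operation, and all three Z alkenes are fixed in the open chain. It pays for this with the uncertain configuration at C12.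

Key step: step 26

## Route

Step 1
Reactants: 1 2-hydroxy-5-methoxybenzaldehyde
Product: 2 2-hydroxy-5-methoxy-3-nitrobenzaldehyde
Conditions: HNO3 (70%), AcOH, 0 °C → rt
Reagents that add atoms: nitric acid, O[N+](=O)[O-]
Why: Electrophilic aromatic nitration; the phenol is the strongest director and its para position carries the methoxy group, so substitution is expected at the free ortho position, which is also meta to the formyl group.

Step 2
Reactants: 2 2-hydroxy-5-methoxy-3-nitrobenzaldehyde
Product: 3 2,5-dimethoxy-3-nitrobenzaldehyde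
Conditions: MeI, K2CO3, DMF, rt → 50 °C
Reagents that add atoms: iodomethane, CI
Why: Williamson ether synthesis (SN2 of the phenoxide on MeI); the acidic nitrophenol is deprotonated by K2CO3 and the aldehyde cannot enolise.

Step 3
Reactants: 3 2,5-dimethoxy-3-nitrobenzaldehyde; 4 cis-but-2-ene
Product: 6 (1R,2S)-1-(2,5-dimethoxy-3-nitrophenyl)-2-methylbut-3-en-1-ol, via diisopinocampheylborinate 5 (not isolated)
Conditions: 4, n-BuLi, KOt-Bu, THF, −78 → −45 °C; (+)-Ipc2BOMe, −78 °C; BF3·OEt2; 3, −78 °C; then NaOH, H2O2, 0 °C → rt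
Reagents that add atoms: (+)-B-methoxydiisopinocampheylborane, COB([C@H]1C[C@H]2C[C@@H]([C@@H]1C)C2(C)C)[C@H]1C[C@H]2C[C@@H]([C@@H]1C)C2(C)C (boron and isopinocampheyl groups of 5 only)
Why: Brown asymmetric crotylboration; the Z-crotylborane reacts through a closed chair transition state, so the Z geometry gives the 14,15-syn product, and the isopinocampheyl groups of the reagent made from (+)-Ipc2BOMe direct addition to the re face of the aldehyde, which sets 15R and 14S; alkaline H2O2 cleaves borinate 5.

Step 4
Reactants: 6 (1R,2S)-1-(2,5-dimethoxy-3-nitrophenyl)-2-methylbut-3-en-1-ol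
Product: 7 2,5-dimethoxy-1-[(1R,2S)-1-methoxy-2-methylbut-3-en-1-yl]-3-nitrobenzene
Conditions: Me3OBF4, 1,8-bis(dimethylamino)naphthalene, 4 Å MS, CH2Cl2, rt
Reagents that add atoms: trimethyloxonium tetrafluoroborate, C[O+](C)C.F[B-](F)(F)F
Why: O-Methylation with a Meerwein salt and a non-nucleophilic proton scavenger; no alkoxide is generated next to the nitroarene and no stereocentre is touched.

Step 5
Reactants: 7 2,5-dimethoxy-1-[(1R,2S)-1-methoxy-2-methylbut-3-en-1-yl]-3-nitrobenzene
Product: 9 (3S,4R)-4-(2,5-dimethoxy-3-nitrophenyl)-4-methoxy-3-methylbutan-1-ol, via B-alkyl-9-borabicyclononane 8 (not isolated)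
Conditions: 9-BBN, THF, 0 °C → rt; then NaOH, H2O2, 0 °C
Reagents that add atoms: 9-borabicyclo[3.3.1]nonane, B1C2CCCC1CCC2 (boron of 8 only); hydrogen peroxide, OO (hydroxyl oxygen of 9)
Why: Anti-Markovnikov hydroboration–oxidation; 9-BBN places boron on the terminal carbon C12 of the monosubstituted alkene and does not reduce the nitro group, and the C–B bond is oxidised to the primary alcohol.

Step 6
Reactants: 9 (3S,4R)-4-(2,5-dimethoxy-3-nitrophenyl)-4-methoxy-3-methylbutan-1-ol
Product: 10 tert-butyl{[(3S,4R)-4-(2,5-dimethoxy-3-nitrophenyl)-4-methoxy-3-methylbutyl]oxy}dimethylsilane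
Conditions: TBSCl, imidazole, DMF, rt
Reagents that add atoms: tert-butyldimethylsilyl chloride, CC(C)(C)[Si](C)(C)Cl
Why: Silyl ether formation; it masks the C12 alcohol so that it is not acylated in step 23.

Step 7
Reactants: 10 tert-butyl{[(3S,4R)-4-(2,5-dimethoxy-3-nitrophenyl)-4-methoxy-3-methylbutyl]oxy}dimethylsilane
Product: 11 3-[(1R,2S)-4-[(tert-butyldimethylsilyl)oxy]-1-methoxy-2-methylbutyl]-2,5-dimethoxyaniline
Conditions: H2 (1 atm), Pd/C (10%), EtOAc, rt
Reagents that add atoms: none
Why: Catalytic hydrogenation of the nitroarene to the aniline; under neutral conditions at 1 atm the benzylic methyl ether and the silyl ether should survive.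

Step 8
Reactants: 12 methyl (R)-3-hydroxy-2-methylpropanoate
Product: 13 methyl (R)-3-[(tert-butyldimethylsilyl)oxy]-2-methylpropanoate
Conditions: TBSCl, imidazole, CH2Cl2, rt
Reagents that add atoms: tert-butyldimethylsilyl chloride, CC(C)(C)[Si](C)(C)Cl
Why: Silylation of the primary alcohol, which becomes C11; the stereocentre is not involved.

Step 9
Reactants: 13 methyl (R)-3-[(tert-butyldimethylsilyl)oxy]-2-methylpropanoate
Product: 14 (R)-3-[(tert-butyldimethylsilyl)oxy]-2-methylpropanal
Conditions: i-Bu2AlH (1.05 equiv), CH2Cl2, −78 °C; aq. KNaC4H4O6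
Reagents that add atoms: none
Why: Partial reduction of the ester with i-Bu2AlH; the aluminium hemiacetal persists at −78 °C until work-up, and the aldehyde is used crude at once so that the α-stereocentre (C10) does not racemise.

Step 10
Reactants: 14 (R)-3-[(tert-butyldimethylsilyl)oxy]-2-methylpropanal; 15 ethyl 2-[bis(2,2,2-trifluoroethoxy)phosphoryl]propanoate
Product: 16 ethyl (2Z,4S)-5-[(tert-butyldimethylsilyl)oxy]-2,4-dimethylpent-2-enoate
Conditions: 15, KN(SiMe3)2, 18-crown-6, THF, −78 °C; then 14
Reagents that add atoms: none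
Why: Still–Gennari olefination (Z-selective Horner–Wadsworth–Emmons reaction); with the trifluoroethyl phosphonate and a dissociated potassium ion, elimination outruns equilibration of the adducts, which gives the Z trisubstituted enoate with the ester cis to C10.

Step 11
Reactants: 16 ethyl (2Z,4S)-5-[(tert-butyldimethylsilyl)oxy]-2,4-dimethylpent-2-enoate
Product: 17 (2Z,4S)-5-[(tert-butyldimethylsilyl)oxy]-2,4-dimethylpent-2-en-1-ol
Conditions: i-Bu2AlH (2.5 equiv), CH2Cl2, −78 °C
Reagents that add atoms: none
Why: 1,2-Reduction of the enoate to the allylic alcohol by i-Bu2AlH; alkene geometry and silyl ether are unaffected.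

Step 12
Reactants: 17 (2Z,4S)-5-[(tert-butyldimethylsilyl)oxy]-2,4-dimethylpent-2-en-1-ol
Product: 18 (2Z,4S)-5-[(tert-butyldimethylsilyl)oxy]-2,4-dimethylpent-2-enal
Conditions: Dess–Martin periodinane, NaHCO3, CH2Cl2, 0 °C
Reagents that add atoms: none
Why: Dess–Martin oxidation under bicarbonate buffer; neither acid nor amine base is present to isomerise the Z enal, which is used directly.

Step 13
Reactants: 19 (R)-4-benzyl-1,3-oxazolidin-2-one; 20 methoxyacetyl chloride
Product: 21 (R)-4-benzyl-3-(methoxyacetyl)-1,3-oxazolidin-2-one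
Conditions: n-BuLi, THF, −78 °C; then 20, −78 → 0 °C
Reagents that add atoms: none
Why: N-Acylation of the lithiated oxazolidinone by the acid chloride (nucleophilic acyl substitution).

Step 14
Reactants: 21 (R)-4-benzyl-3-(methoxyacetyl)-1,3-oxazolidin-2-one; 18 (2Z,4S)-5-[(tert-butyldimethylsilyl)oxy]-2,4-dimethylpent-2-enal
Product: 23 (4R)-4-benzyl-3-[(2R,3S,4Z,6S)-7-[(tert-butyldimethylsilyl)oxy]-3-hydroxy-2-methoxy-4,6-dimethylhept-4-enoyl]-1,3-oxazolidin-2-one, via dibutylboron aldolate 22 (not isolated)
Conditions: 21, Bu2BOTf, Et3N, CH2Cl2, −78 → 0 °C; 18, −78 → −20 °C; then pH 7 buffer, MeOH, H2O2, 0 °C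
Reagents that add atoms: dibutylboryl trifluoromethanesulfonate, CCCCB(CCCC)OS(=O)(=O)C(F)(F)F (boron and butyl groups of 22 only)
Why: Evans syn aldol reaction of a glycolate imide; the Z boron enolate reacts through a Zimmerman–Traxler chair with the auxiliary carbonyl turned away, and the (R)-benzyl group shields one enolate face, which sets the syn pair (2R,3S in the imide, 6S,7S in the target).

Step 15
Reactants: 23 (4R)-4-benzyl-3-[(2R,3S,4Z,6S)-7-[(tert-butyldimethylsilyl)oxy]-3-hydroxy-2-methoxy-4,6-dimethylhept-4-enoyl]-1,3-oxazolidin-2-one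
Product: 24 (4R)-4-benzyl-3-[(2R,3S,4Z,6S)-3,7-bis[(tert-butyldimethylsilyl)oxy]-2-methoxy-4,6-dimethylhept-4-enoyl]-1,3-oxazolidin-2-one
Conditions: TBSOTf, 2,6-lutidine, CH2Cl2, −78 → 0 °C
Reagents that add atoms: tert-butyldimethylsilyl trifluoromethanesulfonate, CC(C)(C)[Si](C)(C)OS(=O)(=O)C(F)(F)F
Why: Silylation of the hindered secondary alcohol with a silyl triflate; it blocks retro-aldol cleavage in the next step and gives the C7 ether that stays until step 28.

Step 16
Reactants: 24 (4R)-4-benzyl-3-[(2R,3S,4Z,6S)-3,7-bis[(tert-butyldimethylsilyl)oxy]-2-methoxy-4,6-dimethylhept-4-enoyl]-1,3-oxazolidin-2-one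
Product: 25 (2S,3S,4Z,6S)-3,7-bis[(tert-butyldimethylsilyl)oxy]-2-methoxy-4,6-dimethylhept-4-en-1-ol
Conditions: LiBH4, MeOH (1 equiv), THF, 0 °C
Reagents that add atoms: none
Why: Reductive cleavage of the N-acyl oxazolidinone by LiBH4 (hydride attacks the exocyclic carbonyl); it gives the C5 alcohol and returns auxiliary 19, and silyl ethers and the alkene are untouched.

Step 17
Reactants: 25 (2S,3S,4Z,6S)-3,7-bis[(tert-butyldimethylsilyl)oxy]-2-methoxy-4,6-dimethylhept-4-en-1-ol
Product: 26 (2R,3S,4Z,6S)-3,7-bis[(tert-butyldimethylsilyl)oxy]-2-methoxy-4,6-dimethylhept-4-enal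
Conditions: Dess–Martin periodinane, NaHCO3, CH2Cl2, 0 °C → rt
Reagents that add atoms: none
Why: Dess–Martin oxidation to the α-methoxy aldehyde without base, so C6 should not epimerise; the aldehyde is not stored.

Step 18
Reactants: 26 (2R,3S,4Z,6S)-3,7-bis[(tert-butyldimethylsilyl)oxy]-2-methoxy-4,6-dimethylhept-4-enal; 27 methyl 2-[bis(2,2,2-trifluoroethoxy)phosphoryl]acetate
Product: 28 methyl (2Z,4S,5S,6Z,8S)-5,9-bis[(tert-butyldimethylsilyl)oxy]-4-methoxy-6,8-dimethylnona-2,6-dienoate
Conditions: 27, KN(SiMe3)2, 18-crown-6, THF, −78 °C; then 26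
Reagents that add atoms: none
Why: Still–Gennari olefination; the kinetically Z-selective Horner–Wadsworth–Emmons reaction at −78 °C installs C4=C5 faster than the α-alkoxy aldehyde can epimerise.

Step 19
Reactants: 28 methyl (2Z,4S,5S,6Z,8S)-5,9-bis[(tert-butyldimethylsilyl)oxy]-4-methoxy-6,8-dimethylnona-2,6-dienoate
Product: 29 (2Z,4S,5S,6Z,8S)-5,9-bis[(tert-butyldimethylsilyl)oxy]-4-methoxy-6,8-dimethylnona-2,6-dien-1-ol
Conditions: i-Bu2AlH (2.5 equiv), CH2Cl2, −78 °C
Reagents that add atoms: none
Why: 1,2-Reduction of the conjugated ester to the Z allylic alcohol by i-Bu2AlH.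

Step 20
Reactants: 29 (2Z,4S,5S,6Z,8S)-5,9-bis[(tert-butyldimethylsilyl)oxy]-4-methoxy-6,8-dimethylnona-2,6-dien-1-ol
Product: 30 (2Z,4S,5S,6Z,8S)-5,9-bis[(tert-butyldimethylsilyl)oxy]-4-methoxy-6,8-dimethylnona-2,6-dienal
Conditions: Dess–Martin periodinane, NaHCO3, CH2Cl2, 0 °C
Reagents that add atoms: none
Why: Dess–Martin oxidation of the allylic alcohol under buffered conditions that should not isomerise the Z enal; it is used at once.

Step 21
Reactants: 30 (2Z,4S,5S,6Z,8S)-5,9-bis[(tert-butyldimethylsilyl)oxy]-4-methoxy-6,8-dimethylnona-2,6-dienal; 15 ethyl 2-[bis(2,2,2-trifluoroethoxy)phosphoryl]propanoate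
Product: 31 ethyl (2Z,4Z,6S,7S,8Z,10S)-7,11-bis[(tert-butyldimethylsilyl)oxy]-6-methoxy-2,8,10-trimethylundeca-2,4,8-trienoate
Conditions: 15, KN(SiMe3)2, 18-crown-6, THF, −78 °C; then 30
Reagents that add atoms: none
Why: Second Still–Gennari olefination with the α-methyl phosphonate; it forms C2=C3 with the ester cis to C4, and at −78 °C the addition should be faster than Z to E isomerisation of the enal.

Step 22
Reactants: 31 ethyl (2Z,4Z,6S,7S,8Z,10S)-7,11-bis[(tert-butyldimethylsilyl)oxy]-6-methoxy-2,8,10-trimethylundeca-2,4,8-trienoate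
Product: 32 (2Z,4Z,6S,7S,8Z,10S)-7,11-bis[(tert-butyldimethylsilyl)oxy]-6-methoxy-2,8,10-trimethylundeca-2,4,8-trienoic acid
Conditions: LiOH·H2O, THF/MeOH/H2O, rt → 40 °C; then 1 M HCl to pH 4, 0 °C
Reagents that add atoms: lithium hydroxide, [Li+].[OH-] (oxygen of the acid hydroxyl)
Why: Saponification of the ethyl ester (acyl–oxygen cleavage by hydroxide); silyl and methyl ethers are stable to LiOH, and the brief mild acidification should not desilylate.

Step 23
Reactants: 32 (2Z,4Z,6S,7S,8Z,10S)-7,11-bis[(tert-butyldimethylsilyl)oxy]-6-methoxy-2,8,10-trimethylundeca-2,4,8-trienoic acid; 11 3-[(1R,2S)-4-[(tert-butyldimethylsilyl)oxy]-1-methoxy-2-methylbutyl]-2,5-dimethoxyaniline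
Product: 33 (2Z,4Z,6S,7S,8Z,10S)-7,11-bis[(tert-butyldimethylsilyl)oxy]-N-{3-[(1R,2S)-4-[(tert-butyldimethylsilyl)oxy]-1-methoxy-2-methylbutyl]-2,5-dimethoxyphenyl}-6-methoxy-2,8,10-trimethylundeca-2,4,8-trienamide
Conditions: BOP-Cl, i-Pr2NEt, CH2Cl2, 0 °C → rt (40 °C if slow)
Reagents that add atoms: none
Why: Amide formation through the mixed carboxylic–phosphinic anhydride made with bis(2-oxo-3-oxazolidinyl)phosphinic chloride, an activation suited to hindered, weakly nucleophilic anilines; no acid chloride is formed, so the 2Z geometry should be kept.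

Step 24
Reactants: 33 tris-TBS amide (name as in step 23)
Product: 34 (2Z,4Z,6S,7S,8Z,10S)-7-[(tert-butyldimethylsilyl)oxy]-11-hydroxy-N-{3-[(1R,2S)-4-hydroxy-1-methoxy-2-methylbutyl]-2,5-dimethoxyphenyl}-6-methoxy-2,8,10-trimethylundeca-2,4,8-trienamide
Conditions: HF·pyridine, pyridine, THF, 0 °C → rt
Reagents that add atoms: none
Why: Selective desilylation; buffered HF·pyridine cleaves the two unhindered primary TBS ethers much faster than the secondary C7 ether, which is shielded by the C6 methoxy and C8 methyl groups.

Step 25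
Reactants: 34 C11,C12-diol (name as in step 24)
Product: 35 (2Z,4Z,6S,7S,8Z,10S)-7-[(tert-butyldimethylsilyl)oxy]-N-{2,5-dimethoxy-3-[(1R,2S)-1-methoxy-2-methyl-4-oxobutyl]phenyl}-6-methoxy-2,8,10-trimethyl-11-oxoundeca-2,4,8-trienamide
Conditions: Dess–Martin periodinane (2.5 equiv), NaHCO3, CH2Cl2, 0 °C, 30–45 min; short pad filtration; used at once
Reagents that add atoms: none
Why: Double Dess–Martin oxidation of the two primary alcohols; no base able to enolise the α-branched, β,γ-unsaturated C11 aldehyde is present, and at 0 °C alcohol oxidation is much faster than any oxidation of the anilide ring.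

Step 26
Reactants: 35 seco dialdehyde (name as in step 25)
Product: 37 19-membered ansa lactam (11R,12S)-11,12-diol bearing the C7 TBS ether, via samarium diolate 36 (not isolated)
Conditions: SmI2 (5 equiv, 0.1 M in THF), THF, slow addition of 35 over 6 h (final 0.002 M), 0 °C → rt; then aq. NaHCO3
Reagents that add atoms: samarium diiodide, I[Sm]I (samarium and iodine of 36 only)
Why: Each aldehyde takes one electron from divalent samarium to give an oxygen-bound trivalent samarium ketyl, and the two carbon radicals (or one ketyl and the second, samarium-coordinated carbonyl, followed by a second electron transfer) join to form C11–C12 as the samarium diolate 36, which aqueous work-up converts into 37. The closest known reaction type is the SmI2-mediated intramolecular pinacol coupling of dialdehydes to cyclic 1,2-diols. The 19-membered ring closes end to end through a carbon–carbon bond between the two chain termini, which both become ring atoms; slow addition at high dilution suppresses intermolecular coupling, and the arene, the anilide, the Z,Z-diene and the Z alkene leave few freely rotating bonds between the two ends. C11 is controlled by C10: in the Felkin–Anh arrangement the C9 alkenyl group lies anti to the forming bond and C12 passes the hydrogen instead of the methyl group, which gives the 10,11-syn relationship (11R). C12 has no neighbouring stereocentre and is fixed only relative to C11: the 11,12-anti diol results when both oxygens sit on samarium in a five-membered O–C–C–O chelate with the two ring arms cis, the arrangement that intramolecular SmI2 pinacol reactions normally follow, but a ring of this size can also take the trans arrangement, so this is the least secure element. Chemoselectivity rests on the large rate difference between aldehydes and the other reducible groups toward SmI2 in THF without HMPA or a proton donor, so the dienamide, the aryl ethers and the silyl ether should stay intact. The step needs 35 with unchanged C10 configuration, which is why 35 is made without base and consumed at once.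

Step 27
Reactants: 37 19-membered ansa lactam (11R,12S)-11,12-diol bearing the C7 TBS ether
Product: 38 19-membered ansa lactam 11,12-bis(methyl ether) bearing the C7 TBS ether
Conditions: Me3OBF4 (8 equiv), 1,8-bis(dimethylamino)naphthalene (10 equiv), 4 Å MS, CH2Cl2, 0 °C → rt
Reagents that add atoms: trimethyloxonium tetrafluoroborate, C[O+](C)C.F[B-](F)(F)F
Why: Double O-methylation with a Meerwein salt and a proton scavenger; hydroxyl oxygen is expected to be alkylated faster than the weakly basic oxygen of the conjugated N-aryl amide, and no base is present that could N-methylate the anilide or epimerise C10.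

Step 28
Reactants: 38 19-membered ansa lactam 11,12-bis(methyl ether) bearing the C7 TBS ether
Product: 39 19-membered ansa lactam with free C7 hydroxyl
Conditions: Bu4NF, THF, 0 °C → rt
Reagents that add atoms: none
Why: Fluoride-induced desilylation driven by Si–F bond formation; methyl ethers, dienamide and arene are inert.

Step 29
Reactants: 39 19-membered ansa lactam with free C7 hydroxyl
Product: 41 19-membered ansa lactam C7 carbamate (hydroquinone dimethyl ether), via N-trichloroacetyl carbamate 40 (not isolated)
Conditions: Cl3CC(O)NCO, CH2Cl2, 0 °C; then K2CO3, MeOH, rt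
Reagents that add atoms: trichloroacetyl isocyanate, O=C=NC(=O)C(Cl)(Cl)Cl
Why: Carbamoylation by addition of the alcohol to the acyl isocyanate, then methanolysis of the trichloroacetyl group of 40; the anilide N–H is far less nucleophilic than the alcohol.

Step 30
Reactants: 41 19-membered ansa lactam C7 carbamate (hydroquinone dimethyl ether)
Product: 42 ansa quinone (18,21-dione)
Conditions: (NH4)2Ce(NO3)6 (2.5 equiv), MeCN/H2O (4:1), −10 → 0 °C
Reagents that add atoms: water, O (both quinone oxygens)
Why: Oxidative demethylation of the 1,4-dimethoxyarene by tetravalent cerium (two one-electron oxidations with attack of water at the two methoxy-bearing carbons); C18 and C21 are the only para-disposed oxygens, so only the para-quinone can form.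

Step 31
Reactants: 42 ansa quinone (18,21-dione)
Product: 43 target hydroquinone CNP0109452.1
Conditions: Na2S2O4, EtOAc/H2O, rt, argon
Reagents that add atoms: none
Why: Dithionite reduction of the quinone to the hydroquinone (two electrons, two protons); nothing else in the molecule is reduced, and the product is kept under argon because it reoxidises in air.

## Compound list

1 | 2-hydroxy-5-methoxybenzaldehyde | COc1ccc(O)c(C=O)c1 | starting material
2 | 2-hydroxy-5-methoxy-3-nitrobenzaldehyde | COc1cc(C=O)c(O)c([N+](=O)[O-])c1 | intermediate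
3 | 2,5-dimethoxy-3-nitrobenzaldehyde | COc1cc(C=O)c(OC)c([N+](=O)[O-])c1 | intermediate
4 | cis-but-2-ene | C/C=C\C | starting material
5 | (1R,2S)-1-(2,5-dimethoxy-3-nitrophenyl)-2-methylbut-3-en-1-yl diisopinocampheylborinate | C=C[C@H](C)[C@@H](OB([C@H]1C[C@H]2C[C@@H]([C@@H]1C)C2(C)C)[C@H]1C[C@H]2C[C@@H]([C@@H]1C)C2(C)C)c1cc(OC)cc([N+](=O)[O-])c1OC | intermediate (not isolated)
6 | (1R,2S)-1-(2,5-dimethoxy-3-nitrophenyl)-2-methylbut-3-en-1-ol | C=C[C@H](C)[C@@H](O)c1cc(OC)cc([N+](=O)[O-])c1OC | intermediate
7 | 2,5-dimethoxy-1-[(1R,2S)-1-methoxy-2-methylbut-3-en-1-yl]-3-nitrobenzene | C=C[C@H](C)[C@@H](OC)c1cc(OC)cc([N+](=O)[O-])c1OC | intermediate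
8 | 9-[(3S,4R)-4-(2,5-dimethoxy-3-nitrophenyl)-4-methoxy-3-methylbutyl]-9-borabicyclo[3.3.1]nonane | C1CC2CCCC(C1)B2CC[C@H](C)[C@@H](OC)c1cc(OC)cc([N+](=O)[O-])c1OC | intermediate (not isolated)
9 | (3S,4R)-4-(2,5-dimethoxy-3-nitrophenyl)-4-methoxy-3-methylbutan-1-ol | OCC[C@H](C)[C@@H](OC)c1cc(OC)cc([N+](=O)[O-])c1OC | intermediate
10 | tert-butyl{[(3S,4R)-4-(2,5-dimethoxy-3-nitrophenyl)-4-methoxy-3-methylbutyl]oxy}dimethylsilane | CC(C)(C)[Si](C)(C)OCC[C@H](C)[C@@H](OC)c1cc(OC)cc([N+](=O)[O-])c1OC | intermediate
11 | 3-[(1R,2S)-4-[(tert-butyldimethylsilyl)oxy]-1-methoxy-2-methylbutyl]-2,5-dimethoxyaniline | CC(C)(C)[Si](C)(C)OCC[C@H](C)[C@@H](OC)c1cc(OC)cc(N)c1OC | intermediate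
12 | methyl (R)-3-hydroxy-2-methylpropanoate | COC(=O)[C@H](C)CO | starting material
13 | methyl (R)-3-[(tert-butyldimethylsilyl)oxy]-2-methylpropanoate | COC(=O)[C@H](C)CO[Si](C)(C)C(C)(C)C | intermediate
14 | (R)-3-[(tert-butyldimethylsilyl)oxy]-2-methylpropanal | O=C[C@H](C)CO[Si](C)(C)C(C)(C)C | intermediate
15 | ethyl 2-[bis(2,2,2-trifluoroethoxy)phosphoryl]propanoate | CCOC(=O)C(C)P(=O)(OCC(F)(F)F)OCC(F)(F)F | starting material
16 | ethyl (2Z,4S)-5-[(tert-butyldimethylsilyl)oxy]-2,4-dimethylpent-2-enoate | CCOC(=O)/C(C)=C\[C@H](C)CO[Si](C)(C)C(C)(C)C | intermediate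
17 | (2Z,4S)-5-[(tert-butyldimethylsilyl)oxy]-2,4-dimethylpent-2-en-1-ol | OC/C(C)=C\[C@H](C)CO[Si](C)(C)C(C)(C)C | intermediate
18 | (2Z,4S)-5-[(tert-butyldimethylsilyl)oxy]-2,4-dimethylpent-2-enal | O=C/C(C)=C\[C@H](C)CO[Si](C)(C)C(C)(C)C | intermediate
19 | (R)-4-benzyl-1,3-oxazolidin-2-one | O=C1N[C@H](Cc2ccccc2)CO1 | starting material
20 | methoxyacetyl chloride | COCC(=O)Cl | starting material
21 | (R)-4-benzyl-3-(methoxyacetyl)-1,3-oxazolidin-2-one | COCC(=O)N1[C@H](Cc2ccccc2)COC1=O | intermediate
22 | dibutylboron aldolate of 23 (O-dibutylboryl at C7) | O=C(N1[C@H](Cc2ccccc2)COC1=O)[C@H](OC)[C@@H](OB(CCCC)CCCC)/C(C)=C\[C@H](C)CO[Si](C)(C)C(C)(C)C | intermediate (not isolated)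
23 | (4R)-4-benzyl-3-[(2R,3S,4Z,6S)-7-[(tert-butyldimethylsilyl)oxy]-3-hydroxy-2-methoxy-4,6-dimethylhept-4-enoyl]-1,3-oxazolidin-2-one | O=C(N1[C@H](Cc2ccccc2)COC1=O)[C@H](OC)[C@@H](O)/C(C)=C\[C@H](C)CO[Si](C)(C)C(C)(C)C | intermediate
24 | (4R)-4-benzyl-3-[(2R,3S,4Z,6S)-3,7-bis[(tert-butyldimethylsilyl)oxy]-2-methoxy-4,6-dimethylhept-4-enoyl]-1,3-oxazolidin-2-one | O=C(N1[C@H](Cc2ccccc2)COC1=O)[C@H](OC)[C@@H](O[Si](C)(C)C(C)(C)C)/C(C)=C\[C@H](C)CO[Si](C)(C)C(C)(C)C | intermediate
25 | (2S,3S,4Z,6S)-3,7-bis[(tert-butyldimethylsilyl)oxy]-2-methoxy-4,6-dimethylhept-4-en-1-ol | OC[C@H](OC)[C@@H](O[Si](C)(C)C(C)(C)C)/C(C)=C\[C@H](C)CO[Si](C)(C)C(C)(C)C | intermediate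
26 | (2R,3S,4Z,6S)-3,7-bis[(tert-butyldimethylsilyl)oxy]-2-methoxy-4,6-dimethylhept-4-enal | O=C[C@H](OC)[C@@H](O[Si](C)(C)C(C)(C)C)/C(C)=C\[C@H](C)CO[Si](C)(C)C(C)(C)C | intermediate
27 | methyl 2-[bis(2,2,2-trifluoroethoxy)phosphoryl]acetate | COC(=O)CP(=O)(OCC(F)(F)F)OCC(F)(F)F | starting material
28 | methyl (2Z,4S,5S,6Z,8S)-5,9-bis[(tert-butyldimethylsilyl)oxy]-4-methoxy-6,8-dimethylnona-2,6-dienoate | COC(=O)/C=C\[C@H](OC)[C@@H](O[Si](C)(C)C(C)(C)C)/C(C)=C\[C@H](C)CO[Si](C)(C)C(C)(C)C | intermediate
29 | (2Z,4S,5S,6Z,8S)-5,9-bis[(tert-butyldimethylsilyl)oxy]-4-methoxy-6,8-dimethylnona-2,6-dien-1-ol | OC/C=C\[C@H](OC)[C@@H](O[Si](C)(C)C(C)(C)C)/C(C)=C\[C@H](C)CO[Si](C)(C)C(C)(C)C | intermediate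
30 | (2Z,4S,5S,6Z,8S)-5,9-bis[(tert-butyldimethylsilyl)oxy]-4-methoxy-6,8-dimethylnona-2,6-dienal | O=C/C=C\[C@H](OC)[C@@H](O[Si](C)(C)C(C)(C)C)/C(C)=C\[C@H](C)CO[Si](C)(C)C(C)(C)C | intermediate
31 | ethyl (2Z,4Z,6S,7S,8Z,10S)-7,11-bis[(tert-butyldimethylsilyl)oxy]-6-methoxy-2,8,10-trimethylundeca-2,4,8-trienoate | CCOC(=O)/C(C)=C\C=C/[C@H](OC)[C@@H](O[Si](C)(C)C(C)(C)C)/C(C)=C\[C@H](C)CO[Si](C)(C)C(C)(C)C | intermediate
32 | (2Z,4Z,6S,7S,8Z,10S)-7,11-bis[(tert-butyldimethylsilyl)oxy]-6-methoxy-2,8,10-trimethylundeca-2,4,8-trienoic acid | OC(=O)/C(C)=C\C=C/[C@H](OC)[C@@H](O[Si](C)(C)C(C)(C)C)/C(C)=C\[C@H](C)CO[Si](C)(C)C(C)(C)C | intermediate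
33 | (2Z,4Z,6S,7S,8Z,10S)-7,11-bis[(tert-butyldimethylsilyl)oxy]-N-{3-[(1R,2S)-4-[(tert-butyldimethylsilyl)oxy]-1-methoxy-2-methylbutyl]-2,5-dimethoxyphenyl}-6-methoxy-2,8,10-trimethylundeca-2,4,8-trienamide | CC(C)(C)[Si](C)(C)OCC[C@H](C)[C@@H](OC)c1cc(OC)cc(c1OC)NC(=O)/C(C)=C\C=C/[C@H](OC)[C@@H](O[Si](C)(C)C(C)(C)C)/C(C)=C\[C@H](C)CO[Si](C)(C)C(C)(C)C | intermediate
34 | (2Z,4Z,6S,7S,8Z,10S)-7-[(tert-butyldimethylsilyl)oxy]-11-hydroxy-N-{3-[(1R,2S)-4-hydroxy-1-methoxy-2-methylbutyl]-2,5-dimethoxyphenyl}-6-methoxy-2,8,10-trimethylundeca-2,4,8-trienamide | OCC[C@H](C)[C@@H](OC)c1cc(OC)cc(c1OC)NC(=O)/C(C)=C\C=C/[C@H](OC)[C@@H](O[Si](C)(C)C(C)(C)C)/C(C)=C\[C@H](C)CO | intermediate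
35 | (2Z,4Z,6S,7S,8Z,10S)-7-[(tert-butyldimethylsilyl)oxy]-N-{2,5-dimethoxy-3-[(1R,2S)-1-methoxy-2-methyl-4-oxobutyl]phenyl}-6-methoxy-2,8,10-trimethyl-11-oxoundeca-2,4,8-trienamide (seco dialdehyde) | O=CC[C@H](C)[C@@H](OC)c1cc(OC)cc(c1OC)NC(=O)/C(C)=C\C=C/[C@H](OC)[C@@H](O[Si](C)(C)C(C)(C)C)/C(C)=C\[C@H](C)C=O | intermediate
36 | bis(diiodosamarium) 11,12-diolate of 37 | I[Sm](I)O[C@H]1[C@@H](O[Sm](I)I)C[C@H](C)[C@@H](OC)c2cc(OC)cc(c2OC)NC(=O)/C(C)=C\C=C/[C@H](OC)[C@@H](O[Si](C)(C)C(C)(C)C)/C(C)=C\[C@@H]1C | intermediate (not isolated)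
37 | 19-membered ansa lactam, (2Z,4Z,8Z)-(6S,7S,10S,11R,12S,14S,15R): 11,12-dihydroxy, 7-O-TBS, 6,15-dimethoxy, 18,21-di-O-methyl | O[C@H]1[C@@H](O)C[C@H](C)[C@@H](OC)c2cc(OC)cc(c2OC)NC(=O)/C(C)=C\C=C/[C@H](OC)[C@@H](O[Si](C)(C)C(C)(C)C)/C(C)=C\[C@@H]1C | intermediate
38 | 19-membered ansa lactam, same configuration: 6,11,12,15-tetramethoxy, 7-O-TBS, 18,21-di-O-methyl | CO[C@H]1[C@@H](OC)C[C@H](C)[C@@H](OC)c2cc(OC)cc(c2OC)NC(=O)/C(C)=C\C=C/[C@H](OC)[C@@H](O[Si](C)(C)C(C)(C)C)/C(C)=C\[C@@H]1C | intermediate
39 | 19-membered ansa lactam, same configuration: 7-hydroxy, 6,11,12,15-tetramethoxy, 18,21-di-O-methyl | CO[C@H]1[C@@H](OC)C[C@H](C)[C@@H](OC)c2cc(OC)cc(c2OC)NC(=O)/C(C)=C\C=C/[C@H](OC)[C@@H](O)/C(C)=C\[C@@H]1C | intermediate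
40 | 7-O-[N-(trichloroacetyl)carbamoyl] derivative of 39 | CO[C@H]1[C@@H](OC)C[C@H](C)[C@@H](OC)c2cc(OC)cc(c2OC)NC(=O)/C(C)=C\C=C/[C@H](OC)[C@@H](OC(=O)NC(=O)C(Cl)(Cl)Cl)/C(C)=C\[C@@H]1C | intermediate (not isolated)
41 | 7-O-carbamoyl 19-membered ansa lactam, 18,21-di-O-methyl hydroquinone | CO[C@H]1[C@@H](OC)C[C@H](C)[C@@H](OC)c2cc(OC)cc(c2OC)NC(=O)/C(C)=C\C=C/[C@H](OC)[C@@H](OC(N)=O)/C(C)=C\[C@@H]1C | intermediate
42 | 7-O-carbamoyl ansa 18,21-quinone | CO[C@H]1[C@@H](OC)C[C@H](C)[C@@H](OC)C2=CC(=O)C=C(NC(=O)/C(C)=C\C=C/[C@H](OC)[C@@H](OC(N)=O)/C(C)=C\[C@@H]1C)C2=O | intermediate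
43 | CNP0109452.1, 7-O-carbamoyl ansa 18,21-hydroquinone | CO[C@H]1[C@@H](OC)C[C@H](C)[C@@H](OC)c2cc(O)cc(c2O)NC(=O)/C(C)=C\C=C/[C@H](OC)[C@@H](OC(N)=O)/C(C)=C\[C@@H]1C | target

## Step count and least certain steps

Total: 31 steps (25 before the key step, 5 after it). Longest linear sequence: 23 steps, from 12 to 43 (steps 8–12 and 14–31). The western branch (1 to 11) has 7 steps.

**Step 26 (key step).** What may go wrong:
- Facial control at C12 may be lost, through the chelate with the ring arms trans or through an open transition state, so that the 12-epimer accompanies or replaces 37.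
- Each aldehyde may be reduced to the alcohol, or intermolecular coupling may occur, if ring closure is slow.
- C10 of 35 may enolise before electron transfer.

Fallback: it sets out from the 12-epimeric product, the (11R,12R)-diol F1, alone or mixed with 37, and returns to 37. The C12 configuration is then set by a ketone reduction instead of by the coupling. Oxidation with TEMPO (cat.) and PhI(OAc)2 in CH2Cl2 should take the less hindered C12 hydroxyl, which is flanked by a methylene group, in preference to the C11 hydroxyl next to the C10 branch. This gives the 11-hydroxy-12-ketone F2. Reduction of F2 with Zn(BH4)2 in Et2O at −20 °C goes through the zinc chelate of the C11 hydroxyl and the ketone, with hydride delivered from the face away from the C10 arm, and gives the 11,12-anti diol 37. Both C12 epimers converge on F2, so a mixture needs no separation.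

**Step 27.** What may go wrong: the amide oxygen may be alkylated in competition with the second, more hindered hydroxyl, or the double methylation may stop halfway.
Fallback: from 37 to 38 by Purdie methylation with MeI and Ag2O (4 Å MS, MeCN, 40 °C, dark). The electrophile is then a silver-activated alkyl iodide, which etherifies hydroxyl groups but does not alkylate a neutral secondary amide. The mode of activation changes, not only the medium. No new compound arises (F0).

**Step 23.** What may go wrong: acylation of the ortho-substituted aniline may be slow, so that the activated 2Z-dienoyl species isomerises to 2E or cyclises through its own diene before the amine attacks.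
Fallback: from ester 31 and aniline 11 directly to 33, without the free acid. AlMe3 (toluene, 0 °C → rt) converts 11 into its dimethylaluminium amide, which attacks the ester carbonyl of 31 at 40–60 °C (Weinreb-type aminolysis). No acyl-activated dienoic acid is involved and step 22 is skipped. No new compound arises (F0).

**Step 3.** What may go wrong: enantiofacial control may be incomplete with the doubly ortho-substituted aryl aldehyde. The syn selectivity from the Z-crotyl geometry is not in doubt. The minor enantiomer would surface as a diastereomeric amide at step 23.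
Fallback: from 3 to 7 under auxiliary control, in five steps in place of steps 3 and 4.
- Evans syn aldol of 3 with commercial (R)-4-benzyl-3-propionyl-2-oxazolidinone (Bu2BOTf, Et3N, CH2Cl2, −78 → 0 °C) gives the aldol adduct F3.
- Me3OBF4 with 1,8-bis(dimethylamino)naphthalene gives its methyl ether F4.
- LiBH4 removes the auxiliary and gives the primary alcohol F5.
- Dess–Martin oxidation gives the aldehyde F6.
- Wittig methylenation (Ph3P=CH2, THF, −78 → 0 °C) gives 7.

The aldol diastereomers can be separated before the auxiliary is removed.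

## Further compounds

F1 | step 26 | (11R,12R)-11,12-diol, the 12-epimer of 37 | O[C@H]1[C@H](O)C[C@H](C)[C@@H](OC)c2cc(OC)cc(c2OC)NC(=O)/C(C)=C\C=C/[C@H](OC)[C@@H](O[Si](C)(C)C(C)(C)C)/C(C)=C\[C@@H]1C
F2 | step 26 | (11R)-11-hydroxy-12-oxo ansa lactam bearing the C7 TBS ether | O[C@H]1C(=O)C[C@H](C)[C@@H](OC)c2cc(OC)cc(c2OC)NC(=O)/C(C)=C\C=C/[C@H](OC)[C@@H](O[Si](C)(C)C(C)(C)C)/C(C)=C\[C@@H]1C
F3 | step 3 | (4R)-4-benzyl-3-[(2R,3R)-3-(2,5-dimethoxy-3-nitrophenyl)-3-hydroxy-2-methylpropanoyl]-1,3-oxazolidin-2-one | O=C(N1[C@H](Cc2ccccc2)COC1=O)[C@H](C)[C@@H](O)c1cc(OC)cc([N+](=O)[O-])c1OC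
F4 | step 3 | (4R)-4-benzyl-3-[(2R,3R)-3-(2,5-dimethoxy-3-nitrophenyl)-3-methoxy-2-methylpropanoyl]-1,3-oxazolidin-2-one | O=C(N1[C@H](Cc2ccccc2)COC1=O)[C@H](C)[C@@H](OC)c1cc(OC)cc([N+](=O)[O-])c1OC
F5 | step 3 | (2S,3R)-3-(2,5-dimethoxy-3-nitrophenyl)-3-methoxy-2-methylpropan-1-ol | OC[C@H](C)[C@@H](OC)c1cc(OC)cc([N+](=O)[O-])c1OC
F6 | step 3 | (2R,3R)-3-(2,5-dimethoxy-3-nitrophenyl)-3-methoxy-2-methylpropanal | O=C[C@H](C)[C@@H](OC)c1cc(OC)cc([N+](=O)[O-])c1OC
F0 | step 27 | none | none
F0 | step 23 | none | none
A1 | alternative 1 | ansa 4-methoxyphenol N-(4-methoxybenzyl) lactam, C21 hydroxyl free, C7 O-TBS | CO[C@H]1[C@@H](OC)C[C@H](C)[C@@H](OC)c2cc(OC)cc(c2O)N(Cc3ccc(OC)cc3)C(=O)/C(C)=C\C=C/[C@H](OC)[C@@H](O[Si](C)(C)C(C)(C)C)/C(C)=C\[C@@H]1C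
A2 | alternative 1 | open-chain pentacarbonyl[(E)-alkenyl(methoxy)carbene]chromium with terminal N-(4-methoxybenzyl) ynamide | C#CN(Cc1ccc(OC)cc1)C(=O)/C(C)=C\C=C/[C@H](OC)[C@@H](O[Si](C)(C)C(C)(C)C)/C(C)=C\[C@H](C)[C@@H](OC)[C@@H](OC)C[C@H](C)[C@@H](OC)/C=C/C(OC)=[Cr](=C=O)(=C=O)(=C=O)(=C=O)=C=O
A3 | alternative 2 | 19-membered (2Z)-en-4-yne lactam, C7 O-triethylsilyl | CO[C@H]1[C@@H](OC)C[C@H](C)[C@@H](OC)c2cc(OC)cc(c2OC)NC(=O)/C(C)=C\C#C[C@H](OC)[C@@H](O[Si](CC)(CC)CC)/C(C)=C\[C@@H]1C
A4 | alternative 2 | 18-membered aryl enynyl ketoxime, hydroxyl anti to the arene, C7 O-triethylsilyl | CO[C@H]1[C@@H](OC)C[C@H](C)[C@@H](OC)c2cc(OC)cc(c2OC)/C(=N/O)/C(C)=C\C#C[C@H](OC)[C@@H](O[Si](CC)(CC)CC)/C(C)=C\[C@@H]1C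
A5 | alternative 3 | 19-membered (2Z)-en-4-yne lactam, C7 O-TBS | CO[C@H]1[C@@H](OC)C[C@H](C)[C@@H](OC)c2cc(OC)cc(c2OC)NC(=O)/C(C)=C\C#C[C@H](OC)[C@@H](O[Si](C)(C)C(C)(C)C)/C(C)=C\[C@@H]1C
A6 | alternative 3 | seco diyne with methyl-capped alkynes at C4 and C5, C7 O-TBS | CC#C[C@H](OC)[C@@H](O[Si](C)(C)C(C)(C)C)/C(C)=C\[C@H](C)[C@@H](OC)[C@@H](OC)C[C@H](C)[C@@H](OC)c1cc(OC)cc(c1OC)NC(=O)/C(C)=C\C#CC
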